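**Plan** (eudesmane numbering throughout, also for the atoms of the monocyclic precursors; α/β refer to the usual drawing with the C10 methyl β)

- **Cuts, in retrosynthetic order:** the aryl–vinyl C–C bond of the coumarate (Heck), the C6–O acyl bond, C6–H (back to the ketone), C1–C10 together with C5–H (ring A), then C4–C5 (Negishi). This leaves (S)-piperitone and a Z-configured five-carbon chain.
- **Enabling feature:** ring B is a p-menthane oxygenated at C6. Quaternary C10 is therefore the β-carbon, and C5 the α-carbon, of a C6=O/C5=C10 enone. A C1 radical tied to C5 through the Z-C3=C4 alkene can reach that enone only at C10.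
- **Forward order:** ring B comes intact from (−)-menthol by oxidation, dehydrogenation and α-iodination. The chain is joined at C4–C5. Ring A is closed last by a light-driven ene-reductase radical cyclisation that makes C1–C10 and C5–H in one event and leaves the alkene at C3=C4.
- **Stereochemistry:** C7 is the isopropyl-bearing centre of (−)-menthol and is never touched. C10 and C5 arise in the key step by same-face delivery of C1 and H, anti to the isopropyl group, which gives the trans-decalin. C6 comes from hydride attack anti to the axial C10 methyl. The Z-alkene comes from the Wittig step and the E-alkene from the Heck step.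

Key step: step 9

Assumption: the ene-reductase variant used in step 9 is picked from a screening panel of old-yellow-enzyme homologues. No other ambiguity arises.

Step 1
Reactants: 1 (−)-menthol
Product: 2 (−)-menthone
Conditions: NaOCl (aq), AcOH, 0 → 25 °C
Reagents that add atoms: none
Why: Hypochlorite oxidation of a secondary alcohol (Stevens oxidation) is fast under mildly acidic conditions and should give the ketone without epimerising the isopropyl-bearing carbon (future C7); no stereocentre is formed.

Step 2
Reactants: 2 (−)-menthone
Product: 3 trimethyl{[(3R,6S)-3-methyl-6-(propan-2-yl)cyclohex-1-en-1-yl]oxy}silane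
Conditions: LiN(i-Pr)2, THF, −78 °C; Me3SiCl
Reagents that add atoms: chlorotrimethylsilane, C[Si](C)(C)Cl
Why: Kinetic enolisation with the hindered lithium amide removes a proton from the CH2 group (future C5) and not from the isopropyl-bearing CH, and O-silylation (silyl enol ether formation) fixes this regiochemistry while both stereocentres stay untouched.

Step 3
Reactants: 3 silyl enol ether
Product: 4 (S)-piperitone, (6S)-3-methyl-6-(propan-2-yl)cyclohex-2-en-1-one
Conditions: Pd(OAc)2 (1 equiv), MeCN, 25 °C
Reagents that add atoms: none
Why: Saegusa–Ito oxidation: divalent palladium takes the enol ether at C5 and β-hydride elimination of the tertiary C10–H gives the C5=C10 enone, so that the methyl-bearing centre is erased on purpose and C7 remains as the only stereocentre.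

Step 4
Reactants: 4 (S)-piperitone
Product: 5 (6S)-2-iodo-3-methyl-6-(propan-2-yl)cyclohex-2-en-1-one
Conditions: I2, pyridine, DMAP (cat.), CH2Cl2, 0 → 25 °C, dark
Reagents that add atoms: iodine, II
Why: Johnson α-iodination (reversible conjugate addition of the pyridine base, iodination of the enolate, elimination) places iodine on the only vinylic C–H, C5, under conditions too weakly basic to enolise towards C7.

Step 5
Reactants: 6 3-[(tert-butyldimethylsilyl)oxy]propanal
Product: 7 (Z)-tert-butyl[(4-iodopent-3-en-1-yl)oxy]dimethylsilane
Conditions: EtPPh3I, n-BuLi, THF, 25 °C; I2, −78 °C; NaN(SiMe3)2, −20 °C; then 6, −78 °C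
Reagents that add atoms: ethyltriphenylphosphonium iodide, CC[P+](c1ccccc1)(c1ccccc1)c1ccccc1.[I-]; iodine, II
Why: Stork–Zhao-type Wittig olefination with the non-stabilised α-iodo ylide runs under kinetic control through the cis-oxaphosphetane and should give the Z-iodoalkene, in which iodine (the future site of C5) and chain carbon C2 are cis, as ring A demands.

Step 6
Reactants: 5 (6S)-2-iodo-3-methyl-6-(propan-2-yl)cyclohex-2-en-1-one; 7 (Z)-vinyl iodide
Product: 10 (6S)-2-[(2Z)-5-{[tert-butyl(dimethyl)silyl]oxy}pent-2-en-2-yl]-3-methyl-6-(propan-2-yl)cyclohex-2-en-1-one, via alkenyllithium 8 (not isolated), via alkenylzinc bromide 9 (not isolated)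
Conditions: 7, t-BuLi (2 equiv), Et2O, −78 °C; ZnBr2, THF, −78 → 0 °C; then 5, Pd2(dba)3 (cat.), tri(2-furyl)phosphine, THF–DMF, 25 → 50 °C
Reagents that add atoms: none
Why: Negishi coupling: iodine–lithium exchange, transmetalation to zinc and the palladium-catalysed coupling with the α-iodoenone all proceed with retention at the alkenyl carbon, so the C4–C5 bond forms with the Z-geometry kept and without a base that could touch C7.

Step 7
Reactants: 10 silyl ether
Product: 11 (6S)-2-[(2Z)-5-hydroxypent-2-en-2-yl]-3-methyl-6-(propan-2-yl)cyclohex-2-en-1-one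
Conditions: HF·pyridine, THF, 0 → 25 °C
Reagents that add atoms: none
Why: Fluoride-mediated desilylation, driven by the strong Si–F bond, frees the primary alcohol, and the buffered medium leaves the dienone and C7 alone.

Step 8
Reactants: 11 primary alcohol
Product: 12 (6S)-2-[(2Z)-5-iodopent-2-en-2-yl]-3-methyl-6-(propan-2-yl)cyclohex-2-en-1-one
Conditions: I2, PPh3, imidazole, CH2Cl2, 0 °C
Reagents that add atoms: iodine, II
Why: Garegg–Samuelsson (Appel-type) iodination turns the primary alcohol into the iodide by SN2 displacement of the oxyphosphonium group under nearly neutral conditions.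

Step 9
Reactants: 12 (6S)-2-[(2Z)-5-iodopent-2-en-2-yl]-3-methyl-6-(propan-2-yl)cyclohex-2-en-1-one
Product: 13 (5R,7S,10R)-eudesm-3-en-6-one (5α-H, 7β-isopropyl, 10β-methyl, trans-fused)
Conditions: flavin-dependent ene-reductase (old yellow enzyme family), NADP+ (cat.), glucose dehydrogenase, D-glucose, K2HPO4/KH2PO4 buffer pH 7.5–DMSO 9:1, N2, cyan LED (about 500 nm), 25 °C
Reagents that add atoms: none
Why: Proposed new method: with the C6 carbonyl of 12 hydrogen-bonded to the histidine/asparagine pair above the reduced flavin, photoexcited flavin hydroquinone should pass one electron into the C1–I bond, and loss of iodide leaves a nucleophilic primary C1 radical held between flavin and enone. The radical adds to C10, the β-carbon of the C6=O/C5=C10 enone, in a 6-endo-trig closure of ring A, and the resulting O/C5/C3-delocalised radical is quenched at C5 by hydrogen-atom transfer from N5–H of the flavin semiquinone, after which NADPH (recycled with glucose) reloads the flavin. The closest known reaction type is the photoenzymatic reductive cyclisation of unactivated alkyl iodides onto α,β-unsaturated carbonyl acceptors in ene-reductases, shown for exo closures ending in tertiary centres; the endo mode, the tetrasubstituted acceptor and the quaternary centre are new. C10 is controlled by the enone face that the pocket turns towards the flavin-side chain (α-face, anti to the 7β-isopropyl group, which stays pseudo-equatorial in the product-like half-chair with the methyl group going axial), and C5 by hydrogen delivery from that same flavin face, anti to the new angular methyl, so that C1 and H add syn and the decalin is trans-fused. The step needs 6-endo over 5-exo closure, C5 over C3 hydrogen delivery and no plain C=C reduction: only attack at C10 is polarity-matched and gives a stabilised radical while C5 is fully substituted, the Z-alkene holds C1 over C10, N5–H sits over Cα/Cβ and far from C3, and tetrasubstituted enones are poor substrates for the native hydride transfer. The neutral medium keeps C7 from epimerising and the C3=C4 alkene out of conjugation, which no tin, silicon or samarium reductant secures together with the face selection.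

Step 10
Reactants: 13 (5R,7S,10R)-eudesm-3-en-6-one
Product: 14 (5R,6R,7S,10R)-eudesm-3-en-6β-ol (axial hydroxyl)
Conditions: (i-Bu)2AlH, CH2Cl2, −78 °C; aq. KNaC4H4O6
Reagents that add atoms: none
Why: 1,2-Reduction with a non-basic aluminium hydride at low temperature: the β-face of the C6 carbonyl is screened by the syn-axial C10 methyl group, so hydride should arrive from the α-face and give the axial 6β-alcohol (as known for 6-oxo steroids) before the C3=C4 alkene can move into conjugation.

Step 11
Reactants: 14 eudesm-3-en-6β-ol
Product: 15 (5R,6R,7S,10R)-eudesm-3-en-6β-yl prop-2-enoate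
Conditions: acryloyl chloride, i-Pr2NEt, DMAP (cat.), CH2Cl2, 0 → 40 °C
Reagents that add atoms: acryloyl chloride, C=CC(=O)Cl
Why: DMAP-catalysed acylation (nucleophilic catalysis) with the small and very reactive acid chloride is chosen because the 6β-hydroxyl is axial and flanked by the C7 isopropyl and C10 methyl groups, and the configuration at C6 is retained since only the O–H bond reacts.

Step 12
Reactants: 15 eudesm-3-en-6β-yl prop-2-enoate; 16 4-iodophenol
Product: 17 (1R,2S,4aR,8aR)-4a,8-dimethyl-2-(propan-2-yl)-1,2,3,4,4a,5,6,8a-octahydronaphthalen-1-yl (2E)-3-(4-hydroxyphenyl)prop-2-enoate (target)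
Conditions: Pd(OAc)2 (cat.), NaHCO3, n-Bu4NCl, DMF, 70 °C
Reagents that add atoms: none
Why: Mizoroki–Heck reaction under Jeffery conditions: aryl–palladium adds to the terminal acrylate carbon and syn β-hydride elimination gives the E-cinnamate, while the trisubstituted C3=C4 alkene is too hindered to insert and the free phenol is tolerated.

**Compound list**

1 | (−)-menthol, (1R,2S,5R)-5-methyl-2-(propan-2-yl)cyclohexan-1-ol | CC(C)[C@@H]1CC[C@@H](C)C[C@H]1O | starting material
2 | (−)-menthone, (2S,5R)-5-methyl-2-(propan-2-yl)cyclohexan-1-one | CC(C)[C@@H]1CC[C@@H](C)CC1=O | intermediate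
3 | trimethyl{[(3R,6S)-3-methyl-6-(propan-2-yl)cyclohex-1-en-1-yl]oxy}silane | CC(C)[C@@H]1CC[C@@H](C)C=C1O[Si](C)(C)C | intermediate
4 | (S)-piperitone, (6S)-3-methyl-6-(propan-2-yl)cyclohex-2-en-1-one | CC(C)[C@@H]1CCC(C)=CC1=O | intermediate
5 | (6S)-2-iodo-3-methyl-6-(propan-2-yl)cyclohex-2-en-1-one | CC1=C(I)C(=O)[C@H](C(C)C)CC1 | intermediate
6 | 3-[(tert-butyldimethylsilyl)oxy]propanal | O=CCCO[Si](C)(C)C(C)(C)C | starting material
7 | (Z)-tert-butyl[(4-iodopent-3-en-1-yl)oxy]dimethylsilane (iodine cis to the chain) | I/C(C)=C\CCO[Si](C)(C)C(C)(C)C | intermediate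
8 | 5-[(tert-butyldimethylsilyl)oxy]pent-2-en-2-yllithium (lithium cis to the chain) | [Li]/C(C)=C\CCO[Si](C)(C)C(C)(C)C | intermediate
9 | {5-[(tert-butyldimethylsilyl)oxy]pent-2-en-2-yl}zinc bromide (zinc cis to the chain) | Br[Zn]/C(C)=C\CCO[Si](C)(C)C(C)(C)C | intermediate
10 | (6S)-2-[(2Z)-5-{[tert-butyl(dimethyl)silyl]oxy}pent-2-en-2-yl]-3-methyl-6-(propan-2-yl)cyclohex-2-en-1-one | CC1=C(/C(C)=C\CCO[Si](C)(C)C(C)(C)C)C(=O)[C@H](C(C)C)CC1 | intermediate
11 | (6S)-2-[(2Z)-5-hydroxypent-2-en-2-yl]-3-methyl-6-(propan-2-yl)cyclohex-2-en-1-one | CC1=C(/C(C)=C\CCO)C(=O)[C@H](C(C)C)CC1 | intermediate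
12 | (6S)-2-[(2Z)-5-iodopent-2-en-2-yl]-3-methyl-6-(propan-2-yl)cyclohex-2-en-1-one | CC1=C(/C(C)=C\CCI)C(=O)[C@H](C(C)C)CC1 | intermediate
13 | (5R,7S,10R)-eudesm-3-en-6-one, (2S,4aR,8aR)-4a,8-dimethyl-2-(propan-2-yl)-3,4,4a,5,6,8a-hexahydronaphthalen-1(2H)-one | CC1=CCC[C@]2(C)CC[C@@H](C(C)C)C(=O)[C@@H]12 | intermediate
14 | (5R,6R,7S,10R)-eudesm-3-en-6β-ol | CC1=CCC[C@]2(C)CC[C@@H](C(C)C)[C@@H](O)[C@@H]12 | intermediate
15 | (5R,6R,7S,10R)-eudesm-3-en-6β-yl prop-2-enoate | CC1=CCC[C@]2(C)CC[C@@H](C(C)C)[C@@H](OC(=O)C=C)[C@@H]12 | intermediate
16 | 4-iodophenol | Oc1ccc(I)cc1 | starting material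
17 | (5R,6R,7S,10R)-eudesm-3-en-6β-yl (E)-4-hydroxycinnamate | CC1=CCC[C@]2(C)CC[C@@H](C(C)C)[C@@H](OC(=O)/C=C/c3ccc(O)cc3)[C@@H]12 | target

**Total step count:** 12.
**Longest linear sequence:** 11 steps (1 → 17 through steps 1–4 and 6–12).

**Steps most likely to fail**

1. **Step 9 (Proposed new method).**
   - What may go wrong: the bulky tetrasubstituted enone may not bind productively, hydrodeiodination may outrun the slow 6-endo closure, or face selection at C10 may be poor.
   - Fallback with known chemistry, setting out from 12 and coming back at 13: a tin-hydride Giese-type cyclisation (Bu3SnH added slowly, AIBN, benzene, 80 °C) should close the same C1–C10 bond.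
   - The delocalised radical is then expected to take hydrogen mainly at the less hindered C3, which gives the conjugated enone (7S,10R)-eudesm-4-en-6-one F1.
   - Its C10 epimer is a diastereomer because C7 is intact, and it is removed by chromatography before any base is used.
   - Deconjugative protonation follows (KOt-Bu, t-BuOH–THF, then inverse quench into cold aqueous AcOH). The C3=C4–C5=C6 dienolate is protonated at C5, anti to the angular methyl, which returns 13.

2. **Step 6.**
   - What may go wrong: sluggish oxidative addition and transmetalation between two hindered partners, homocoupling, or erosion of the Z-geometry.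
   - Fallback setting out from 2 and 7 and coming back at 10: palladium-catalysed α-alkenylation of the ketone enolate [LiN(SiMe3)2, Pd2(dba)3, P(t-Bu)3, THF] joins C4–C5 at the unhindered CH2 of menthone. C10 is then still a stereocentre that holds C5 and C7 equatorial.
   - This gives the all-equatorial alkenylmenthone (2R,3R,6S)-2-[(2Z)-5-{[tert-butyl(dimethyl)silyl]oxy}pent-2-en-2-yl]-3-methyl-6-(propan-2-yl)cyclohexan-1-one F2.
   - Soft enolisation (Me3SiOTf, Et3N) gives the trimethylsilyl dienol ether F3.
   - Saegusa–Ito oxidation with Pd(OAc)2 then installs C5=C10 and returns 10.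

3. **Step 11.**
   - What may go wrong: incomplete acylation of the hindered axial hydroxyl, or polymerisation of the acrylate during the longer reaction time.
   - Fallback setting out from 14 and coming back at 17: (diethoxyphosphoryl)acetic acid with DCC acylates through the phosphonoketene, which accepts hindered alcohols. This should give eudesm-3-en-6β-yl (diethoxyphosphoryl)acetate F4.
   - A Masamune–Roush Horner–Wadsworth–Emmons olefination with 4-hydroxybenzaldehyde (LiCl, DBU, MeCN) then builds the E-cinnamate and gives 17 directly, without 15 and step 12.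

**Further compounds**

F1 | step 9 | (7S,10R)-eudesm-4-en-6-one | CC1=C2C(=O)[C@H](C(C)C)CC[C@@]2(C)CCC1
F2 | step 6 | (2R,3R,6S)-2-[(2Z)-5-{[tert-butyl(dimethyl)silyl]oxy}pent-2-en-2-yl]-3-methyl-6-(propan-2-yl)cyclohexan-1-one | C[C@@H]1CC[C@@H](C(C)C)C(=O)[C@H]1/C(C)=C\CCO[Si](C)(C)C(C)(C)C
F3 | step 6 | trimethylsilyl dienol ether of F2 (C5=C6 enol ether, C10 and C7 centres kept) | C[C@@H]1CC[C@@H](C(C)C)C(O[Si](C)(C)C)=C1/C(C)=C\CCO[Si](C)(C)C(C)(C)C
F4 | step 11 | (5R,6R,7S,10R)-eudesm-3-en-6β-yl (diethoxyphosphoryl)acetate | CC1=CCC[C@]2(C)CC[C@@H](C(C)C)[C@@H](OC(=O)CP(=O)(OCC)OCC)[C@@H]12
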